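**Retrosynthetic overview**
1. Locants: C1 is the tertiary carbinol carbon (carries CH2OAc), C2 and C3 are the benzoate carbons, C4=C5 is the alkene, and C6 is the acetate carbon. β is the ring face of the C1 hydroxyl, so the target is 1β-OH, 2β-OBz, 3α-OBz, 6α-OAc.
2. Enabling feature: the oxygen on C1 and the olefinic carbon C4 face each other 1,4 across the six-membered ring, and C6 next to C1 is oxygenated. Bonding O(C1) to C4 and raising C6 to the enol ether level turns the cyclohexene into a 7-oxabicyclo[2.2.1]hept-5-ene whose atoms C1, C6, C5, C4 and O form a 2-(oxymethyl)-3-alkoxyfuran.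
3. Key disconnection: C1–C2 and C3–C4 together, by Diels–Alder reaction of that furan (chiral 3-alkoxy group as traceless auxiliary) with (E)-1,2-diborylethene as a trans-ethene-1,2-diol equivalent. C–B to C–O with retention gives the 2β,3α-diol.
4. Endgame: dibenzoylation, enol ether hydrolysis (auxiliary leaves, C6 ketone), β-elimination of the bridge oxygen from C4 (C4=C5 and C1–OH appear), hydroxyl-directed reduction at C6, acetylation.
5. Ring order: the furan is made first (gold catalysis), the carbocycle and oxygen bridge form together in the key step, and the temporary oxygen bridge is then opened.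

Key step: step 4

Assumption: the auxiliary shields one furan face, as in the s-trans enol ether model given in step 4, with the face chosen by the enantiomer of alcohol 4; both enantiomers are equally available.
Abbreviations: TBS = tert-butyldimethylsilyl, Bcat = 1,3,2-benzodioxaborol-2-yl, Bz = benzoyl, Aux = trans-2-phenylcyclohexyl. Target locants C1–C6 are used for all intermediates and coincide with the bicycloheptene locants.

**Step 1**
Reactants: 1 3,3-diethoxyprop-1-yne; 2 2-[(tert-butyldimethylsilyl)oxy]acetaldehyde
Product: 3 (±)-1-[(tert-butyldimethylsilyl)oxy]-5,5-diethoxypent-3-yn-2-ol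
Conditions: n-BuLi, THF, −78 °C; then 2, −78 → 0 °C; aq. NH4Cl
Reagents that add atoms: none
Why: 1,2-Addition of a lithium acetylide to an aldehyde is reliable on α-silyloxy aldehydes, and the new carbinol centre may be racemic because it becomes the sp2 carbon C1 of the furan in step 2.

**Step 2**
Reactants: 3 propargylic alcohol acetal; 4 trans-2-phenylcyclohexan-1-ol, used as whichever enantiomer delivers the (1S,2S,3S,4S) diol in step 4
Product: 5 2-(TBSOCH2)-3-(Aux-O)furan, i.e. tert-butyldimethyl({3-[(trans-2-phenylcyclohexyl)oxy]furan-2-yl}methoxy)silane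
Conditions: Ph3PAuNTf2 (2 mol%), 4 (5 equiv, excess recovered), 5 Å MS, CH2Cl2, rt
Reagents that add atoms: none
Why: Gold-catalysed alkoxylative cycloisomerisation of acetal-bearing propargylic alcohols to 3-alkoxyfurans: alcohol 4 adds to the activated alkyne carbon next to the carbinol, the hydroxyl closes onto the acetal carbon to give the five-membered ring, and loss of two ethanol molecules aromatises, with the stereocentres of 4 untouched.

**Step 3**
Reactants: 6 (E)-1,2-bis(tributylstannyl)ethene; 7 2-chloro-1,3,2-benzodioxaborole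
Product: 8 (E)-1,2-bis(1,3,2-benzodioxaborol-2-yl)ethene
Conditions: 7 (2.1 equiv), CH2Cl2, 0 °C → rt; solid washed with pentane
Reagents that add atoms: none
Why: Tin-to-boron exchange of an alkenylstannane with a chloroborane (electrophilic ipso substitution) proceeds with retention of the E geometry, and the tin chloride should wash out with pentane.

**Step 4**
Reactants: 5 2-(TBSOCH2)-3-(Aux-O)furan; 8 (E)-1,2-bis(Bcat)ethene
Product: 10 (1S,2S,3S,4S)-1-(TBSOCH2)-6-(Aux-O)-7-oxabicyclo[2.2.1]hept-5-ene-2-exo,3-endo-diol (2β-OH and 3α-OH; oxygen bridge on the β face), via bis(catecholboronate) cycloadduct 9 (not isolated)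
Conditions: 8 (1.3 equiv), 2,6-di-tert-butylpyridine (10 mol%), toluene, rt → 45 °C; then THF, 30% H2O2, aq. NaOH, 0 °C; diastereomers removed by chromatography
Reagents that add atoms: hydrogen peroxide, OO
Why: Proposed new method: a normal-electron-demand Diels–Alder reaction in which the furan of 5, made electron-rich and less aromatic by its 3-alkoxy group, adds suprafacially through C1 and C4 to the alkene of 8, whose LUMO is lowered by two vacant boron p orbitals, so that C1–C2 and C3–C4 form in one concerted asynchronous event, after which alkaline H2O2 replaces each C–B by C–O with retention (1,2-metallate shift). The closest known reaction types are the cycloaddition of (E)-1,2-bis(catecholboryl)ethene to simple 1,3-dienes followed by oxidation to trans-cyclohexene-1,2-diols and the room-temperature irreversible cycloadditions of 3-alkoxyfurans to maleimides, whose combination on a furan has not been shown. The step closes the carbocycle C1–C6 by intermolecular [4π+2π] cycloaddition and thereby makes the furan ring the dihydrofuran half of the 7-oxabicyclo[2.2.1]heptene, and no ring is closed in the oxidation. The C2/C3 trans relation is fixed by the E geometry of 8; the relation to C1 and C4 (boron on C2 exo = β, boron on C3 endo = α) is expected from the transition state that places the boryl group on C3, which stabilises the charge building up as nucleophilic C1 attacks C2, endo under C5 and keeps the other boryl group away from the bulky C6 alkoxy group; the absolute sense comes from the auxiliary, whose s-trans enol ether conformer (carbinol H in the furan plane) holds the phenyl ring behind one furan face, so the dienophile with its large endo boryl group must approach the other. The step therefore needs orientation (exo/endo) and π-facial selectivity, no regiochemical question arises because 8 is symmetric, and minor diastereomers can be removed at 10 or 11 while the auxiliary is still attached. Enol ether, silyl ether and the β-alkoxyboronate units should tolerate cold basic peroxide, in which migration from boron to oxygen should outrun β-elimination of the bridge oxygen.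

**Step 5**
Reactants: 10 bicyclic 2-exo,3-endo-diol
Product: 11 (1S,2S,3R,4S)-1-(TBSOCH2)-6-(Aux-O)-7-oxabicyclo[2.2.1]hept-5-ene-2-exo,3-endo-diyl dibenzoate
Conditions: BzCl (3 equiv), pyridine, DMAP (cat.), CH2Cl2, 0 °C → rt
Reagents that add atoms: benzoyl chloride, O=C(Cl)c1ccccc1
Why: DMAP-catalysed acylation of the two secondary alcohols under basic conditions leaves the acid-labile enol ether and all stereocentres untouched.

**Step 6**
Reactants: 11 bicyclic dibenzoate
Product: 13 (1S,2S,3R)-1-(TBSOCH2)-1-hydroxy-6-oxocyclohex-4-ene-2,3-diyl dibenzoate (1β-OH and 2β-OBz and 3α-OBz), via 6-oxo-7-oxanorbornane 12 (not isolated)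
Conditions: PPTS (cat.), acetone/H2O, 0 °C → rt; then Et3N, CH2Cl2, 0 °C
Reagents that add atoms: water, O
Why: Acid hydrolysis of the enol ether (protonation at C5, water onto C6, loss of 4) gives the strained β-alkoxy ketone 12, and deprotonation at C5, the only enolisable position since C1 is quaternary, expels the bridge oxygen from C4 (E1cB retro-oxa-Michael), which places the alkene at C4=C5 and frees the C1 hydroxyl without touching the C1–O bond or any stereocentre of the target.

**Step 7**
Reactants: 13 enone
Product: 14 (1R,2S,3R,6S)-1-(TBSOCH2)-1,6-dihydroxycyclohex-4-ene-2,3-diyl dibenzoate (6α-OH)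
Conditions: Me4NBH(OAc)3, MeCN/AcOH (1:1), −30 °C
Reagents that add atoms: none
Why: Hydroxyl-directed reduction (Evans–Saksena type): the C1β hydroxyl exchanges onto boron and hydride is delivered intramolecularly to the β face of C6, so the new hydroxyl is α (trans to C1–OH), while esters and the undirected enone are inert to triacetoxyborohydride.

**Step 8**
Reactants: 14 allylic alcohol
Product: 16 target, (1R,2S,3R,6S)-6-acetoxy-1-(acetoxymethyl)-1-hydroxycyclohex-4-ene-2,3-diyl dibenzoate, via triol 15 (not isolated)
Conditions: Et3N·3HF, MeCN, rt; concentrate; then Ac2O, pyridine, 0 °C → rt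
Reagents that add atoms: acetic anhydride, CC(=O)OC(C)=O
Why: Weakly acidic fluoride desilylation avoids benzoate migration, and Ac2O/pyridine without DMAP acetylates the primary and the secondary hydroxyl but not the hindered tertiary C1 hydroxyl.

**Compound list**
1 | 3,3-diethoxyprop-1-yne | C#CC(OCC)OCC | starting material
2 | 2-[(tert-butyldimethylsilyl)oxy]acetaldehyde | O=CCO[Si](C)(C)C(C)(C)C | starting material
3 | (±)-1-[(tert-butyldimethylsilyl)oxy]-5,5-diethoxypent-3-yn-2-ol | CCOC(OCC)C#CC(O)CO[Si](C)(C)C(C)(C)C | intermediate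
4 | trans-2-phenylcyclohexan-1-ol (one enantiomer; the SMILES omit its stereocentres, here and wherever it is carried as Aux) | OC1CCCCC1c1ccccc1 | starting material
5 | 2-(TBSOCH2)-3-[(trans-2-phenylcyclohexyl)oxy]furan | CC(C)(C)[Si](C)(C)OCc1occc1OC1CCCCC1c1ccccc1 | intermediate
6 | (E)-1,2-bis(tributylstannyl)ethene | CCCC[Sn](CCCC)(CCCC)/C=C/[Sn](CCCC)(CCCC)CCCC | starting material
7 | 2-chloro-1,3,2-benzodioxaborole | ClB1Oc2ccccc2O1 | starting material
8 | (E)-1,2-bis(1,3,2-benzodioxaborol-2-yl)ethene | O1c2ccccc2OB1/C=C/B1Oc2ccccc2O1 | intermediate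
9 | cycloadduct, 2-exo,3-endo-bis(Bcat)-7-oxabicyclo[2.2.1]hept-5-ene (configuration as 10) | CC(C)(C)[Si](C)(C)OC[C@@]12O[C@@H](C=C1OC1CCCCC1c1ccccc1)[C@@H](B1Oc3ccccc3O1)[C@@H]2B1Oc2ccccc2O1 | intermediate
10 | (1S,2S,3S,4S) bicyclic 2-exo,3-endo-diol | CC(C)(C)[Si](C)(C)OC[C@@]12O[C@@H](C=C1OC1CCCCC1c1ccccc1)[C@@H](O)[C@@H]2O | intermediate
11 | (1S,2S,3R,4S) bicyclic 2-exo,3-endo-dibenzoate | CC(C)(C)[Si](C)(C)OC[C@@]12O[C@@H](C=C1OC1CCCCC1c1ccccc1)[C@@H](OC(=O)c1ccccc1)[C@@H]2OC(=O)c1ccccc1 | intermediate
12 | (1S,2S,3R,4S) 6-oxo-7-oxabicyclo[2.2.1]heptane-2-exo,3-endo-diyl dibenzoate with C1 CH2OTBS | CC(C)(C)[Si](C)(C)OC[C@@]12O[C@@H](CC1=O)[C@@H](OC(=O)c1ccccc1)[C@@H]2OC(=O)c1ccccc1 | intermediate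
13 | (1S,2S,3R) enone, 1β-OH, 2β-OBz, 3α-OBz | CC(C)(C)[Si](C)(C)OC[C@@]1(O)C(=O)C=C[C@@H](OC(=O)c2ccccc2)[C@@H]1OC(=O)c1ccccc1 | intermediate
14 | (1R,2S,3R,6S) 6α-alcohol | CC(C)(C)[Si](C)(C)OC[C@@]1(O)[C@@H](O)C=C[C@@H](OC(=O)c2ccccc2)[C@@H]1OC(=O)c1ccccc1 | intermediate
15 | (1R,2S,3R,6S) triol (CH2OH, 1β-OH, 6α-OH) | OC[C@@]1(O)[C@@H](O)C=C[C@@H](OC(=O)c2ccccc2)[C@@H]1OC(=O)c1ccccc1 | intermediate
16 | (1R,2S,3R,6S)-6-acetoxy-1-(acetoxymethyl)-1-hydroxycyclohex-4-ene-2,3-diyl dibenzoate | CC(=O)OC[C@@]1(O)[C@@H](OC(C)=O)C=C[C@@H](OC(=O)c2ccccc2)[C@@H]1OC(=O)c1ccccc1 | target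

Total step count: 8. Longest linear sequence: 7 (steps 1, 2, 4, 5, 6, 7, 8).

**Steps most likely to fail**

**Step 4.**
- What may go wrong: the diboronate may react too slowly with the furan, the exo/endo orientation or the π-facial control may erode, or boron may be lost together with the bridge oxygen by β-elimination before oxidation.
- Fallback (known chemistry): it sets out from 5 and returns at 13.
  - Furan 5, whose Aux enantiomer is chosen for the required face, is heated with commercial vinylene carbonate (toluene, sealed tube, 110 °C, BHT). This is the classical furan/vinylene carbonate cycloaddition, run under equilibrating conditions that favour the exo carbonate cycloadduct F1.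
  - PPTS in aqueous acetone, then Et3N, gives the enone 2β,3β-carbonate F2.
  - Brief K2CO3/MeOH at 0 °C gives the enone 1β,2β,3β-triol F3.
  - A Mitsunobu reaction (PPh3, DIAD, BzOH) at the allylic, less hindered C3 hydroxyl inverts C3 and installs its benzoate, giving the 3α-benzoate 2β-alcohol F4.
  - BzCl/pyridine/DMAP at C2–OH gives 13.

**Step 2.**
- What may go wrong: liberated ethanol may compete with the hindered secondary alcohol for the gold-activated alkyne, and the electron-rich furan may decompose under acid.
- Fallback: it sets out from 4 and returns at 5.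
  - Ullmann-type etherification of commercial 3-bromofuran with 4 (CuI, 3,4,7,8-tetramethyl-1,10-phenanthroline, Cs2CO3, toluene, 110 °C) gives 3-(Aux-O)furan F5.
  - Alkoxy-directed lithiation at furan C2 (n-BuLi, THF, −78 → 0 °C) followed by paraformaldehyde gives the furfuryl alcohol F6.
  - TBSCl/imidazole gives 5.

**Step 7.**
- What may go wrong: the tertiary hydroxyl may exchange slowly onto boron, so that reduction stalls or facial selectivity is poor.
- Fallback: it sets out from 13 and returns at 16.
  - External hydride under Luche conditions (NaBH4, CeCl3·7H2O, MeOH, −78 °C) is expected to attack pseudo-axially, anti to the axial C1 hydroxyl, and to give the 6β-alcohol F7.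
  - A Mitsunobu reaction with acetic acid (PPh3, DIAD) inverts C6 and installs its acetate at the same time, giving the 6α-acetate silyl ether F8.
  - Et3N·3HF gives the primary alcohol F9.
  - Ac2O/pyridine gives 16.

**Further compounds**
F1 | step 4 | exo (2β,3β) cyclic carbonate cycloadduct of 5 and vinylene carbonate | CC(C)(C)[Si](C)(C)OC[C@@]12O[C@@H](C=C1OC1CCCCC1c1ccccc1)[C@@H]3OC(=O)O[C@H]23
F2 | step 4 | enone 2β,3β-carbonate with 1β-OH and C1 CH2OTBS | CC(C)(C)[Si](C)(C)OC[C@@]1(O)C(=O)C=C[C@@H]2OC(=O)O[C@H]12
F3 | step 4 | enone 1β,2β,3β-triol with C1 CH2OTBS | CC(C)(C)[Si](C)(C)OC[C@@]1(O)C(=O)C=C[C@H](O)[C@@H]1O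
F4 | step 4 | enone 3α-benzoate 2β-alcohol | CC(C)(C)[Si](C)(C)OC[C@@]1(O)C(=O)C=C[C@@H](OC(=O)c2ccccc2)[C@@H]1O
F5 | step 2 | 3-[(trans-2-phenylcyclohexyl)oxy]furan | c1cc(OC2CCCCC2c2ccccc2)co1
F6 | step 2 | {3-[(trans-2-phenylcyclohexyl)oxy]furan-2-yl}methanol | OCc1occc1OC1CCCCC1c1ccccc1
F7 | step 7 | 6β-alcohol (C6 epimer of 14) | CC(C)(C)[Si](C)(C)OC[C@@]1(O)[C@H](O)C=C[C@@H](OC(=O)c2ccccc2)[C@@H]1OC(=O)c1ccccc1
F8 | step 7 | 6α-acetate of 14 (C1 CH2OTBS) | CC(C)(C)[Si](C)(C)OC[C@@]1(O)[C@@H](OC(C)=O)C=C[C@@H](OC(=O)c2ccccc2)[C@@H]1OC(=O)c1ccccc1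
F9 | step 7 | 6α-acetate primary alcohol | OC[C@@]1(O)[C@@H](OC(C)=O)C=C[C@@H](OC(=O)c2ccccc2)[C@@H]1OC(=O)c1ccccc1
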